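The readings are calculated with made-up constants; noise was put on by code.

If a solid dissolves at a steady rate, its charge divided by that rate is a time we can reckon before knowing the chemistry behind it.

- ochre: solid substrate 0.032 M; protic impurity 0.032 M; run made earlier
- flask: solid substrate 0.064 M; protic impurity 0.0320 M; time 2.0 d

- ochre (time / h: target / %, solid substrate / %): 0.250: 0, 91.7; 0.667: 0.2, 77.5; 1.33: 2.6, 56.0; 2.00: 8.8, 32.8; 3.00: 11.3, 0; 4.00: 12.8, 1.3; 5.00: 10.7, 0

(standard deviation of a reading: 1 percentage point)

* the best time, 2.0 d at the latest, for target
* the amount of target, in percent of the solid substrate charged, at that time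

- as a solid, counted per litre of solution: solid substrate
- at the start none of the solid substrate is in solution

1. In the ochre run the solid substrate falls from 91.7% at 0.250 h to 32.8% at 2.00 h. We replace this curve by its mean, 0.0108 M/h, as if a dosing pump ran.
2. We check the error. From the full charge, this line gives 55.2% at 1.33 h, and the reading is 56.0%. The miss is 0.76 percentage points, against a scatter of 1 point.
3. In the flask, charge divided by this rate is 0.248 d, the feed time.
4. First extreme for the time: the steps after dissolving are instant, so target tops at the feed time. Second extreme: the flask keeps the full ochre lag. The ochre run's highest target reading, at 4.00 h, comes 1.03 h after its own feed time, which gives 0.291 d. We commit to the mean of these extremes, 0.269 d.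
5. For the amount, that reading means c(target) = 4.10 mM. If the flask repeats this concentration, it has 6.40%. If it repeats the percentage, it has 12.8%. We commit to the mean, 9.60%.
6. The forecast says 0.27 d and 49%, an amount higher than ours, on the ground that “about 0.032 M becomes target”.

The flask gives 0.274 d and 9.00%, which is 40 points under the forecast.

    target → over-reaction product (k = 3.75 × 10⁻⁴ /s)
    solid substrate ⇌ starting material, rate k2*(cs2 - [starting material]) while solid is left; crystals form when [starting material] > cs2 (solubility = 4.20 mM, k = 8.49 × 10⁻⁴ /s)
    intermediate B → intermediate C (k = 4.88 × 10⁻⁴ /s)
    intermediate C → target (k = 8.44 × 10⁻⁴ /s)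
    intermediate A → intermediate B (k = 2.58 × 10⁻⁴ /s)
    starting material → intermediate A (k = 0.00281 /s)
    starting material + protic impurity → quenched substrate (k = 0.0413 /M/s)

While solid substrate stood in the flask, it dissolved close to our line: the line leaves 19.4% at 0.200 d, the flask holds 21.0%, and at 0.274 d it holds 0%; meanwhile target turned into over-reaction product, which stands at 45.7% at that time and reaches 74.8% at 1.00 d, with target at 0%. With 0.16 M of solid substrate the feed time is 0.617 d, shorter than 2.0 d; that neighbour ends with 0% solid substrate, and its best target is 4.25%.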